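You cannot read a share from the first row of Wednesday's run: complex with three exchanged stands at 0% and complex with four exchanged at 0.2%, both below the scatter of 0.5 percentage points. Starting complex reads clearly from that row on, so use it as your clock.

| setting | Wednesday's | Saturday's | Friday's | south-west | north | west | south |
|---|---|---|---|---|---|---|---|
| starting complex | 0.20 M | 0.28 M | 0.44 M | 0.20 M | 0.20 M (fed, over 2.00 d) | 0.20 M | 0.20 M |
| incoming ligand | 1.8 equiv | 1.8 equiv | 1.8 equiv | 1.80 equiv | 1.80 equiv | 1.80 equiv | 1.80 equiv (fed, over 2.00 d) |
| remark | run made earlier | run made earlier | run made earlier | a closed flask charged with all of it at once and left for 2.5 d | a stirred flask in which starting complex is dosed at a steady rate over 2.00 d without added volume, worked up at 2.5 d | a single well-mixed tank run continuously and read at steady state, 2.5 d in it on average | all but incoming ligand at the start; incoming ligand goes in evenly over 2.00 d, the run ends at 2.5 d |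
| time |  |  |  | 2.5 d | 2.5 d |  | 2.5 d |

- Wednesday's (time / d: complex with three exchanged / %, complex with four exchanged / %, starting complex / %): 0.208: 0, 0.2, 69.8; 0.333: 0, 0.2, 58.2; 0.500: 0.6, 0, 45.8; 0.833: 1.3, 0, 31.6; 1.67: 5.6, 1.8, 15.4; 2.50: 5.0, 3.0, 9.9
- Saturday's (time / h: complex with three exchanged / %, complex with four exchanged / %, starting complex / %): 8.00: 0.8, 0, 48.0; 15.0: 2.8, 0.2, 29.9; 25.0: 3.7, 1.1, 17.7; 30.0: 5.2, 1.0, 14.8; 40.0: 6.3, 2.8, 9.8; 50.0: 6.2, 4.0, 8.7
- Friday's (time / h: complex with three exchanged / %, complex with four exchanged / %, starting complex / %): 3.00: 0.1, 0.2, 62.8; 10.0: 2.7, 0.2, 28.3; 15.0: 3.7, 0.8, 18.2; 25.0: 7.0, 2.8, 10.8; 40.0: 7.3, 5.2, 6.7; 50.0: 8.2, 6.3, 4.7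

(readings scatter by 0.5 percentage points)

- the stated concentrations are those of everything mixed, before any reaction; amounts are the same in each set-up
- the feed brings no volume worth counting
- the earlier runs were made in a closed, stirred flask
- a reading or a percentage of complex with three exchanged counts all its forms, free or not
- a reading of starting complex is of its free form alone

- the set-up with the highest share of complex with three exchanged in all that became complex with three exchanged or complex with four exchanged, at the outlet or at the end ("none" if the first two lie within 2 percentage points) (south-west / north / west / south / none)
- share of complex with three exchanged in all that became complex with three exchanged or complex with four exchanged, at the outlet or at the end, south-west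
- share of complex with three exchanged in all that became complex with three exchanged or complex with four exchanged, at the outlet or at the end, north
- share of complex with three exchanged in all that became complex with three exchanged or complex with four exchanged, at the outlet or at the end, west
- share of complex with three exchanged in all that became complex with three exchanged or complex with four exchanged, at the outlet or at the end, south

Start at the foot of Wednesday's table. It reads 9.9% of free starting complex, which is 1.00 decades down, the common logarithm of charged over free starting complex. There the share of complex with three exchanged in the two products, the selectivity, reads 62.5%.

Go up one row, to 1.67 d. You read 0.812 decades and 75.7%.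

Now take the last rows of the other tables. Saturday's reads 1.06 decades and 60.8%. Friday's reads 1.33 decades and 56.6%.

The charge runs from 0.20 M to 0.44 M, yet across these four readings the share falls as decades grow. Each share carries the scatter of its readings.

South-west repeats Wednesday's recipe and time. So my own reckoning puts it at 1.00 decades and about 62.5%. These readings come from closed flasks, so I carry this reckoning to no fed flask and no tank.

The forecast holds that “product distribution follows integrated ligand exposure”. It gives south-west 63%, north 70%, west 47% and south 80%, and it names south as best.

    complex with three exchanged + incoming ligand → leaving ligand + complex with four exchanged (k = 0.0230 /M/min)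
    starting complex + complex with three exchanged ⇌ idle adduct, settled at all times (K = 160 /M)
    starting complex + incoming ligand → leaving ligand + complex with one exchanged (k = 0.00370 /M/min)
    complex with one exchanged + incoming ligand → leaving ligand + complex with two exchanged (k = 0.00230 /M/min)
    complex with two exchanged + incoming ligand → leaving ligand + complex with three exchanged (k = 8.70 × 10⁻⁴ /M/min)

South-west gives 56.8%, which is 6.2 points under the forecast. North gives 65.7%, west 50.3% and south 76.9%, so south comes out best. South-west ends with 10% of its starting complex free, which is 0.983 decades. North ends with 23% of its starting complex free, which is 0.631 decades, 0.373 below Wednesday's reading of 1.00. North's neighbour is charged with 1.10 equiv of incoming ligand. That neighbour ends with 41% of its starting complex free, so it stands at 0.383 decades, fewer than north. Its share is 83.9%, higher than north's.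

Readings and results come from a simulation on assumed constants, and the scatter is random.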